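**Retrosynthetic overview**

1. The ten-membered ring is closed last, by ring-closing metathesis at C4=C5 of an acyclic diene; the ring size enforces the Z geometry.
2. C10–C1 comes from a boron anti-aldol of an α′-acyloxy ethyl ketone with 4-methylpent-4-enal; the C8 ester steers both new centres.
3. Key bond C8–O: asymmetric α-acyloxylation of a cis-lactone aldehyde by [3,3] transfer of the intact epoxyangelate from an N-methyl-O-acylhydroxylamine. This one step installs the side chain, the C8 centre and the control element for the aldol.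
4. The five-membered lactone ring is made first: syn-selective zinc Barbier allylation of acrolein with a Baylis–Hillman-derived bromide, kinetic resolution, acid lactonisation.
5. The side chain comes from angelic acid by Sharpless epoxidation and oxidation.

Assumption: positions are given in germacranolide numbering (C1 carbinol, C4=C5 alkene, C6 lactone O–CH, C7, C8 acyloxy, C9 ketone, C10 CHMe, C11=C13 methylene, C12 lactone carbonyl), and the phosphoric acid in step 11 is taken as whichever enantiomer is matched with the substrate bias.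

**Route**

Step 1
Reactants: 1 ethyl 3,3-diethoxypropanoate
Product: 2 3,3-diethoxypropanal
Conditions: iBu2AlH (1.05 equiv), CH2Cl2, −78 °C; aq. potassium sodium tartrate
Reagents that add atoms: none
Why: Partial ester reduction, since the aluminium hemiacetal is stable at −78 °C and releases the aldehyde only on work-up; no stereocentre.

Step 2
Reactants: 2 3,3-diethoxypropanal; 3 methyl acrylate
Product: 4 methyl 5,5-diethoxy-3-hydroxy-2-methylidenepentanoate (racemic)
Conditions: DABCO (30 mol%), MeOH, rt, 48 h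
Reagents that add atoms: none
Why: Morita–Baylis–Hillman reaction of an unhindered aliphatic aldehyde; the racemic carbinol centre is erased in step 3.

Step 3
Reactants: 4 methyl 5,5-diethoxy-3-hydroxy-2-methylidenepentanoate
Product: 5 methyl (2Z)-2-(bromomethyl)-5,5-diethoxypent-2-enoate
Conditions: NBS, Me2S, CH2Cl2, 0 °C to rt
Reagents that add atoms: N-bromosuccinimide, O=C1CCC(=O)N1Br
Why: Corey–Kim-type activation of the alcohol and SN2′ delivery of bromide gives the conjugated Z allylic bromide under non-acidic conditions that spare the acetal.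

Step 4
Reactants: 5 methyl (2Z)-2-(bromomethyl)-5,5-diethoxypent-2-enoate; 6 acrolein
Product: 7 methyl (3RS,4RS)-3-(2,2-diethoxyethyl)-4-hydroxy-2-methylidenehex-5-enoate (syn racemate)
Conditions: Zn dust, THF/sat. aq. NH4Cl (2:1), 0 °C to rt
Reagents that add atoms: none
Why: Zinc Barbier allylation (1,2-addition) through a chair transition state in which the Z-allylzinc carries its C8 arm axial, giving the syn C6/C7 adduct that later closes to the cis-lactone.

Step 5
Reactants: 7 methyl (3RS,4RS)-3-(2,2-diethoxyethyl)-4-hydroxy-2-methylidenehex-5-enoate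
Product: 8 methyl (3S,4S)-3-(2,2-diethoxyethyl)-4-hydroxy-2-methylidenehex-5-enoate (recovered enantiomer, at most 50%)
Conditions: Ti(OiPr)4 (15 mol%), L-(+)-diisopropyl tartrate (18 mol%), tBuOOH (0.6 equiv), 4 Å molecular sieves, CH2Cl2, −20 °C, to about 55% conversion
Reagents that add atoms: none
Why: Sharpless kinetic resolution of a secondary vinyl carbinol: with the L-(+)-tartrate the (4R) enantiomer is epoxidised fast and the (3S,4S) alcohol (C6 S, C7 S) is left, while the electron-poor acrylate is inert.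

Step 6
Reactants: 8 methyl (3S,4S)-3-(2,2-diethoxyethyl)-4-hydroxy-2-methylidenehex-5-enoate
Product: 10 2-[(2S,3S)-2-ethenyl-4-methylidene-5-oxooxolan-3-yl]acetaldehyde, via lactone diethyl acetal 9 (not isolated)
Conditions: TsOH·H2O (20 mol%), THF/H2O (4:1), 40 °C
Reagents that add atoms: water, O
Why: Acid-catalysed lactonisation (closes the cis-fused five-membered lactone through the C12–O bond) followed by acetal hydrolysis; neither stereocentre is epimerisable under these conditions.

Step 7
Reactants: 11 angelic acid, (2Z)-2-methylbut-2-enoic acid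
Product: 12 (2Z)-2-methylbut-2-en-1-ol
Conditions: LiAlH4, Et2O, 0 °C
Reagents that add atoms: none
Why: Hydride reduction of the acid at low temperature keeps the Z geometry.

Step 8
Reactants: 12 (2Z)-2-methylbut-2-en-1-ol
Product: 13 [(2S,3R)-2,3-dimethyloxiran-2-yl]methanol
Conditions: Ti(OiPr)4 (10 mol%), L-(+)-diethyl tartrate (12 mol%), tBuOOH, 4 Å molecular sieves, CH2Cl2, −20 °C
Reagents that add atoms: tert-butyl hydroperoxide, CC(C)(C)OO
Why: Sharpless asymmetric epoxidation: the L-(+)-tartrate delivers oxygen to the face that gives the (2S,3R) epoxy alcohol, and the Z alkene fixes the trans relationship of the two methyl groups.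

Step 9
Reactants: 13 [(2S,3R)-2,3-dimethyloxiran-2-yl]methanol
Product: 14 (2R,3R)-2,3-dimethyloxirane-2-carboxylic acid (epoxyangelic acid)
Conditions: RuCl3 (2 mol%), NaIO4 (2.2 equiv), MeCN/EtOAc/H2O, 0 °C to rt
Reagents that add atoms: water, O
Why: Catalytic ruthenium tetroxide oxidation of the primary alcohol to the acid leaves the epoxide untouched; the C2 descriptor changes from S to R by priority only.

Step 10
Reactants: 14 (2R,3R)-2,3-dimethyloxirane-2-carboxylic acid
Product: 16 O-[(2R,3R)-2,3-dimethyloxirane-2-carbonyl]-N-methylhydroxylamine (free base, used at once), via acyl imidazole 15 (not isolated)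
Conditions: CDI, CH2Cl2, 0 °C; MeNHOH·HCl, rt; cold aq. NaHCO3 wash
Reagents that add atoms: N-methylhydroxylamine hydrochloride, CNO.Cl
Why: Carbonyldiimidazole activation, then acylation of the hydroxylamine at oxygen because its nitrogen is protonated; the quaternary α-carbon slows O-to-N acyl shift of the free base.

Step 11
Reactants: 10 2-[(2S,3S)-2-ethenyl-4-methylidene-5-oxooxolan-3-yl]acetaldehyde; 16 O-[(2R,3R)-2,3-dimethyloxirane-2-carbonyl]-N-methylhydroxylamine
Product: 19 (1R)-1-[(2S,3S)-2-ethenyl-4-methylidene-5-oxooxolan-3-yl]-2-oxoethyl (2R,3R)-2,3-dimethyloxirane-2-carboxylate, via N-acyloxy enamine 17 (not isolated), via N-methyl imine 18 (not isolated)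
Conditions: 16 (1.3 equiv), TRIP [3,3′-bis(2,4,6-triisopropylphenyl)-1,1′-binaphthyl-2,2′-diyl hydrogen phosphate] (10 mol%, enantiomer matched with the substrate), Amberlite CG50, toluene, 30 °C; then H2O
Reagents that add atoms: water, O
Why: Proposed new method: chiral-phosphoric-acid-catalysed asymmetric α-acyloxylation by [3,3]-sigmatropic oxygen transfer, in which 10 condenses with 16 to enamine 17, whose N-protonated, phosphate-paired form rearranges through a six-membered chair (the acyl carbonyl oxygen bonds to C8 as the weak N–O bond breaks) to imine 18, hydrolysed on work-up; oxygen is delivered to the enamine face anti to C6 and its cis vinyl group (C7–H eclipsing the enamine, A(1,3) control), which gives 8R, and the chiral ion pair is chosen to reinforce that face, while the resin traps MeNH2 so that neither the acid catalyst nor the α-methylene lactone is consumed; closest known reactions are the racemic α-acyloxylation of aldehydes and ketones with N-methyl-O-acylhydroxylamine hydrochlorides and the phosphoric-acid-catalysed asymmetric Fischer indolization, a [3,3] shift of an N-protonated ene-hydrazine run with the same amine-scavenging resin.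

Step 12
Reactants: 19 (1R)-1-[(2S,3S)-2-ethenyl-4-methylidene-5-oxooxolan-3-yl]-2-oxoethyl (2R,3R)-2,3-dimethyloxirane-2-carboxylate
Product: 20 (1R)-1-[(2S,3S)-2-ethenyl-4-methylidene-5-oxooxolan-3-yl]-2-hydroxybutyl (2R,3R)-2,3-dimethyloxirane-2-carboxylate (both C9 epimers)
Conditions: EtMgBr (1.1 equiv), THF, −78 °C, inverse addition; sat. aq. NH4Cl at −78 °C
Reagents that add atoms: ethylmagnesium bromide, CC[Mg]Br
Why: Grignard addition to the aldehyde is far faster at −78 °C than attack on the esters or the enoate, and the cold quench limits 1,2-acyl shift; the new C9 centre is oxidised away in step 13.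

Step 13
Reactants: 20 (1R)-1-[(2S,3S)-2-ethenyl-4-methylidene-5-oxooxolan-3-yl]-2-hydroxybutyl (2R,3R)-2,3-dimethyloxirane-2-carboxylate
Product: 21 (1R)-1-[(2S,3S)-2-ethenyl-4-methylidene-5-oxooxolan-3-yl]-2-oxobutyl (2R,3R)-2,3-dimethyloxirane-2-carboxylate
Conditions: Dess–Martin periodinane, NaHCO3, CH2Cl2, 0 °C to rt
Reagents that add atoms: none
Why: Dess–Martin oxidation under buffered conditions gives the α-acyloxy ethyl ketone without epimerising C8.

Step 14
Reactants: 22 ethyl 4-methylpent-4-enoate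
Product: 23 4-methylpent-4-enal
Conditions: iBu2AlH (1.05 equiv), CH2Cl2, −78 °C; aq. potassium sodium tartrate
Reagents that add atoms: none
Why: Partial ester reduction as in step 1; no stereocentre.

Step 15
Reactants: 21 (1R)-1-[(2S,3S)-2-ethenyl-4-methylidene-5-oxooxolan-3-yl]-2-oxobutyl (2R,3R)-2,3-dimethyloxirane-2-carboxylate; 23 4-methylpent-4-enal
Product: 25 (1R,3S,4S)-1-[(2S,3S)-2-ethenyl-4-methylidene-5-oxooxolan-3-yl]-4-hydroxy-3,7-dimethyl-2-oxooct-7-en-1-yl (2R,3R)-2,3-dimethyloxirane-2-carboxylate, via boron enolate 24 (not isolated)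
Conditions: (c-C6H11)2BCl (1.5 equiv), Me2NEt (1.8 equiv), Et2O, −78 to 0 °C; then 23, −78 to −20 °C; MeOH/pH 7 buffer, then SiO2
Reagents that add atoms: none
Why: Paterson anti-aldol: the ethyl side is enolised to the E enol borinate, and in the chair transition state the α′-acyloxy group (α′-H eclipsed, ester towards the aldehyde, C7 outwards) directs the aldehyde to one face, setting C10 S and C1 S with the methyl and hydroxyl anti.

Step 16
Reactants: 25 (1R,3S,4S)-1-[(2S,3S)-2-ethenyl-4-methylidene-5-oxooxolan-3-yl]-4-hydroxy-3,7-dimethyl-2-oxooct-7-en-1-yl (2R,3R)-2,3-dimethyloxirane-2-carboxylate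
Product: 26 (3aS,4R,6S,7S,10Z,11aS)-7-hydroxy-6,10-dimethyl-3-methylidene-2,5-dioxo-2,3,3a,4,5,6,7,8,9,11a-decahydrocyclodeca[b]furan-4-yl (2R,3R)-2,3-dimethyloxirane-2-carboxylate (target)
Conditions: second-generation Hoveyda–Grubbs catalyst RuCl2(H2IMes)(=CH-C6H4-2-OiPr) (10 mol%), 1,4-benzoquinone (20 mol%), toluene (1 mM), 80 °C
Reagents that add atoms: none
Why: Ring-closing metathesis of the C6 vinyl group with the 1,1-disubstituted alkene closes the ten-membered ring as the Z trisubstituted olefin (the ring-favoured geometry); the α-methylene lactone cannot compete because it could only give a four- or nine-membered ring.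

**Compound list**

1 | ethyl 3,3-diethoxypropanoate | CCOC(=O)CC(OCC)OCC | starting material
2 | 3,3-diethoxypropanal | O=CCC(OCC)OCC | intermediate
3 | methyl acrylate | C=CC(=O)OC | starting material
4 | methyl 5,5-diethoxy-3-hydroxy-2-methylidenepentanoate (racemic) | C=C(C(=O)OC)C(O)CC(OCC)OCC | intermediate
5 | methyl (2Z)-2-(bromomethyl)-5,5-diethoxypent-2-enoate | BrC/C(C(=O)OC)=C\CC(OCC)OCC | intermediate
6 | acrolein | C=CC=O | starting material
7 | methyl (3RS,4RS)-3-(2,2-diethoxyethyl)-4-hydroxy-2-methylidenehex-5-enoate (syn racemate, both enantiomers drawn) | C=C[C@H](O)[C@@H](CC(OCC)OCC)C(=C)C(=O)OC.C=C[C@@H](O)[C@H](CC(OCC)OCC)C(=C)C(=O)OC | intermediate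
8 | methyl (3S,4S)-3-(2,2-diethoxyethyl)-4-hydroxy-2-methylidenehex-5-enoate | C=C[C@H](O)[C@@H](CC(OCC)OCC)C(=C)C(=O)OC | intermediate
9 | (4S,5S)-4-(2,2-diethoxyethyl)-5-ethenyl-3-methylideneoxolan-2-one (not isolated) | C=C1C(=O)O[C@@H](C=C)[C@H]1CC(OCC)OCC | intermediate
10 | 2-[(2S,3S)-2-ethenyl-4-methylidene-5-oxooxolan-3-yl]acetaldehyde | C=C1C(=O)O[C@@H](C=C)[C@H]1CC=O | intermediate
11 | angelic acid, (2Z)-2-methylbut-2-enoic acid | C/C=C(/C)C(=O)O | starting material
12 | (2Z)-2-methylbut-2-en-1-ol | C/C=C(/C)CO | intermediate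
13 | [(2S,3R)-2,3-dimethyloxiran-2-yl]methanol | OC[C@]1(C)O[C@@H]1C | intermediate
14 | (2R,3R)-2,3-dimethyloxirane-2-carboxylic acid | OC(=O)[C@]1(C)O[C@@H]1C | intermediate
15 | 1-[(2R,3R)-2,3-dimethyloxirane-2-carbonyl]-1H-imidazole (not isolated) | O=C(n1ccnc1)[C@]1(C)O[C@@H]1C | intermediate
16 | O-[(2R,3R)-2,3-dimethyloxirane-2-carbonyl]-N-methylhydroxylamine | CNOC(=O)[C@]1(C)O[C@@H]1C | intermediate
17 | (E)-N-acyloxy-N-methyl enamine of 10 (not isolated) | C=C1C(=O)O[C@@H](C=C)[C@H]1/C=C/N(C)OC(=O)[C@]1(C)O[C@@H]1C | intermediate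
18 | N-methyl imine of 19 (not isolated) | C=C1C(=O)O[C@@H](C=C)[C@H]1[C@@H](OC(=O)[C@]2(C)O[C@@H]2C)/C=N/C | intermediate
19 | (1R)-1-[(2S,3S)-2-ethenyl-4-methylidene-5-oxooxolan-3-yl]-2-oxoethyl (2R,3R)-2,3-dimethyloxirane-2-carboxylate | C=C1C(=O)O[C@@H](C=C)[C@H]1[C@@H](OC(=O)[C@]2(C)O[C@@H]2C)C=O | intermediate
20 | (1R)-1-[(2S,3S)-2-ethenyl-4-methylidene-5-oxooxolan-3-yl]-2-hydroxybutyl (2R,3R)-2,3-dimethyloxirane-2-carboxylate (C9 epimers) | C=C1C(=O)O[C@@H](C=C)[C@H]1[C@@H](OC(=O)[C@]2(C)O[C@@H]2C)C(O)CC | intermediate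
21 | (1R)-1-[(2S,3S)-2-ethenyl-4-methylidene-5-oxooxolan-3-yl]-2-oxobutyl (2R,3R)-2,3-dimethyloxirane-2-carboxylate | C=C1C(=O)O[C@@H](C=C)[C@H]1[C@@H](OC(=O)[C@]2(C)O[C@@H]2C)C(=O)CC | intermediate
22 | ethyl 4-methylpent-4-enoate | C=C(C)CCC(=O)OCC | starting material
23 | 4-methylpent-4-enal | C=C(C)CCC=O | intermediate
24 | (E)-dicyclohexylboron enolate of 21 (not isolated) | C=C1C(=O)O[C@@H](C=C)[C@H]1[C@@H](OC(=O)[C@]2(C)O[C@@H]2C)/C(OB(C2CCCCC2)C2CCCCC2)=C\C | intermediate
25 | (1R,3S,4S)-1-[(2S,3S)-2-ethenyl-4-methylidene-5-oxooxolan-3-yl]-4-hydroxy-3,7-dimethyl-2-oxooct-7-en-1-yl (2R,3R)-2,3-dimethyloxirane-2-carboxylate | C=C1C(=O)O[C@@H](C=C)[C@H]1[C@@H](OC(=O)[C@]2(C)O[C@@H]2C)C(=O)[C@@H](C)[C@@H](O)CCC(C)=C | intermediate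
26 | (3aS,4R,6S,7S,10Z,11aS)-7-hydroxy-6,10-dimethyl-3-methylidene-2,5-dioxo-2,3,3a,4,5,6,7,8,9,11a-decahydrocyclodeca[b]furan-4-yl (2R,3R)-2,3-dimethyloxirane-2-carboxylate | C=C1C(=O)O[C@H]2/C=C(/C)CC[C@H](O)[C@H](C)C(=O)[C@H](OC(=O)[C@]3(C)O[C@@H]3C)[C@@H]12 | target

**Step count and risk**

Total steps: 16. Longest linear sequence: 11 steps (steps 1–6, 11–13, 15, 16).

Three steps most likely to fail:

Step 11 (the proposed new C–O bond formation). Risks are a slow or unselective rearrangement, O-to-N acyl shift of 16, and amine addition to the methylene lactone. The fallback uses the known amine-catalysed α-acyloxylation of aldehydes with diacyl peroxides. It sets out from 10 (with acid 14) and comes back at 19. Acid 14 is coupled with urea–hydrogen peroxide and dicyclohexylcarbodiimide (CH2Cl2, 0 °C) to bis[(2R,3R)-2,3-dimethyloxirane-2-carbonyl] peroxide F1. Aldehyde 10 is then treated with F1 and (R)-2-(triphenylmethyl)pyrrolidine (10 mol%, THF, 0 °C), whose enamine is attacked on the unshielded face to give 19 directly.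

Step 12 (ethyl Grignard next to an ester, an epoxy ester and a methylene lactone; acyl migration to the new alkoxide). The fallback sets out from 19 and comes back at 21, replacing steps 12 and 13. Vinyl bromide is added by the Nozaki–Hiyama–Kishi reaction (CrCl2, NiCl2 1 mol%, DMF/THF, rt), which tolerates esters and enoates, to give (1R)-1-[(2S,3S)-2-ethenyl-4-methylidene-5-oxooxolan-3-yl]-2-hydroxybut-3-en-1-yl (2R,3R)-2,3-dimethyloxirane-2-carboxylate F2. Redox isomerisation of this allylic alcohol with RuCl(C5H5)(PPh3)2 and Et3NHPF6 (dioxane, 90 °C) then gives ethyl ketone 21 without any oxidant.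

Step 16 (ten-membered ring closure onto a 1,1-disubstituted alkene). The fallback is a relay ring-closing metathesis; it sets out from 21 and comes back at 26. Geraniol is O-allylated (NaH, allyl bromide, THF) to (2E)-3,7-dimethyl-1-(prop-2-en-1-yloxy)octa-2,6-diene F3. The remote alkene is epoxidised (mCPBA, CH2Cl2, 0 °C) to 2,2-dimethyl-3-[(3E)-3-methyl-5-(prop-2-en-1-yloxy)pent-3-en-1-yl]oxirane F4, which is cleaved (H5IO6, THF/H2O) to (4E)-4-methyl-6-(prop-2-en-1-yloxy)hex-4-enal F5. The aldol of 21 with this aldehyde under the conditions of step 15 gives (1R,3S,4S,7E)-1-[(2S,3S)-2-ethenyl-4-methylidene-5-oxooxolan-3-yl]-4-hydroxy-3,7-dimethyl-2-oxo-9-(prop-2-en-1-yloxy)non-7-en-1-yl (2R,3R)-2,3-dimethyloxirane-2-carboxylate F6. With the same ruthenium catalyst the carbene loads on the terminal allyl ether, expels 2,5-dihydrofuran and is thereby placed on C4, from where closure onto the C6 vinyl group gives 26.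

Further compounds

F1 | step 11 | bis[(2R,3R)-2,3-dimethyloxirane-2-carbonyl] peroxide | O=C(OOC(=O)[C@]1(C)O[C@@H]1C)[C@]1(C)O[C@@H]1C
F2 | step 12 | (1R)-1-[(2S,3S)-2-ethenyl-4-methylidene-5-oxooxolan-3-yl]-2-hydroxybut-3-en-1-yl (2R,3R)-2,3-dimethyloxirane-2-carboxylate (carbinol epimers) | C=C1C(=O)O[C@@H](C=C)[C@H]1[C@@H](OC(=O)[C@]2(C)O[C@@H]2C)C(O)C=C
F3 | step 16 | (2E)-3,7-dimethyl-1-(prop-2-en-1-yloxy)octa-2,6-diene | C=CCOC/C=C(\C)CCC=C(C)C
F4 | step 16 | 2,2-dimethyl-3-[(3E)-3-methyl-5-(prop-2-en-1-yloxy)pent-3-en-1-yl]oxirane (racemic) | C=CCOC/C=C(\C)CCC1OC1(C)C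
F5 | step 16 | (4E)-4-methyl-6-(prop-2-en-1-yloxy)hex-4-enal | C=CCOC/C=C(\C)CCC=O
F6 | step 16 | (1R,3S,4S,7E)-1-[(2S,3S)-2-ethenyl-4-methylidene-5-oxooxolan-3-yl]-4-hydroxy-3,7-dimethyl-2-oxo-9-(prop-2-en-1-yloxy)non-7-en-1-yl (2R,3R)-2,3-dimethyloxirane-2-carboxylate | C=C1C(=O)O[C@@H](C=C)[C@H]1[C@@H](OC(=O)[C@]2(C)O[C@@H]2C)C(=O)[C@@H](C)[C@@H](O)CC/C(C)=C/COCC=C
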